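(The numbers in the tables stem from a simulated flask for substances that don't exist; noise was put on by code.)

If you repeat these flasks, plot ln(target/substrate) against time instead of the percentages, and watch for the moment that line crosses zero.

the same everywhere: substrate 0.033 M
- south-east: partner 2.5 equiv; protic impurity 0.033 M; run made earlier
- north-east: partner 5.1 equiv; protic impurity 0.033 M; run made earlier
- oak: partner 2.00 equiv; protic impurity 0.0330 M; time 2.5 min
- alder: partner 3.00 equiv; protic impurity 0.0330 M; time 2.5 min
- birch: partner 4.50 equiv; protic impurity 0.0330 M; time 2.5 min

- south-east (time / min: substrate / %, target / %): 0.333: 97.0, 1.5; 0.667: 97.2, 2.3; 1.00: 94.1, 5.9; 1.33: 91.1, 10.5; 2.00: 78.0, 20.7; 2.50: 69.1, 28.3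
- north-east (time / min: substrate / %, target / %): 0.200: 98.0, 3.0; 0.333: 95.8, 3.5; 0.500: 94.4, 7.2; 0.667: 86.9, 12.9; 1.00: 72.0, 29.3; 1.50: 39.6, 58.6; 2.50: 5.2, 94.5

(scatter of a reading: 1 percentage point)

- the numbers in the tables scatter with a standard deviation of 1 percentage point

1. which of these there is most of at the end, counted by the substrate in it, oak (target / substrate)
2. which of these there is most of at the end, counted by the substrate in it, alder (target / substrate)
3. which of these there is most of at the end, counted by the substrate in it, birch (target / substrate)
4. the largest of these amounts at the end, in percent of the substrate charged, oak
5. the largest of these amounts at the end, in percent of the substrate charged, alder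
6. the largest of these amounts at the end, in percent of the substrate charged, birch

Follow the logarithm of the ratio of target to substrate: in the north-east run, from 1.00 min to 2.50 min, it climbs at 2.53 /min. Two numbers then describe a run: this rate, and the height the line must climb. Scaled by partner equivalents, the north-east rate gives 1.24 /min for the south-east run, whose readings from 1.00 min to 2.50 min give 1.25 /min, so take the rate as proportional to equivalents.

The height is the rate times the time, less the final logarithm: 3.43 from north-east and 4.00 from south-east, with mean 3.71.

Height over rate is the crossing time, the moment target equals substrate, which plays the part of an induction time in this autocatalytic curve. For alder, at 1.49 /min, it is 2.49 min, against the asked 2.5 min. Then ln(target/substrate) at the end is the height times (asked time over crossing time, less one). The two heights separately put alder's crossing at 2.30 min and 2.68 min, either side of the asked time. My reckoning therefore gives target 22.6% in oak, 50.4% in alder and 86.7% in birch.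

The forecast differs: substrate 82% in oak, target 89% in birch, and for alder substrate 51%, “essentially a coin toss, with substrate slightly favoured”, where my reckoning leans to target.

Alder ends with substrate 54.1%, oak with substrate 82.1%, birch with target 86.0%, so the forecast stands. Partner at 2.81 equiv or 3.18 equiv moves alder's end substrate by 6 points, while its gap from even is 4.1 points. Alder's final logarithm, −0.164, at rate 1.49 /min, puts its crossing at 2.61 min, beside the 2.49 min reckoned.

    partner + protic impurity → quenched reagent (k = 0.180 /M/s)
    substrate + partner → target (k = 0.00710 /M/s)
    substrate + partner + target → 2 target (k = 10.0 /M²/s)

Reckon the crossing time as the inverse square of the substrate charge, the power that the rate of the third step carries with partner equivalents held; protic impurity in this neighbour of alder stands at 1.65 equiv. With the height held, alder's recipe at 0.020 M crosses at 6.79 min, which gives substrate 91.2%. That flask ends with substrate 90.7%.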